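The tetrahydrofuran is disconnected at C2–C3. C2 of that ring is at once benzylic and bonded to the ring oxygen O1, so in an open vanillyl ether its C–H bond is the weakest and most hydridic one; this feature is exploited. In one operation, photocatalytic hydrogen-atom abstraction at that OCH2 group and 5-exo addition of the radical to a tethered (E)-vinyl sulfone close the only saturated ring and create C2 and C3, steered by the auxiliary-derived C4 centre. The precursor is an acyclic bis-silylated homoallylic vanillyl ether bearing C4, its syringylmethyl group and a CH=CH–SO2Ph arm whose outer carbon becomes the C3 methyl after desulfonylation.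

Key step: step 12

Remark: the stereo tags of the target read (2R,3R,4R) with ring numbering O1, C2 (aryl), C3 (methyl), C4 (arylmethyl), C5, i.e. 2,3-trans and 3,4-trans; this all-trans isomer is the one planned for.

Step 1
Reactants: 1 syringaldehyde (4-hydroxy-3,5-dimethoxybenzaldehyde)
Product: 2 3,5-dimethoxy-4-(triisopropylsilyloxy)benzaldehyde
Conditions: TIPSCl, imidazole, DMAP (cat.), DMF, rt
Reagents that add atoms: triisopropylsilyl chloride (TIPSCl), CC(C)[Si](Cl)(C(C)C)C(C)C
Why: Imidazole-mediated O-silylation of the acidic phenol; the bulky triisopropylsilyl ether is chosen because it should withstand the amide base, borohydride, mild acid and metathesis to come and carries no weak C–H bond that could compete in step 12.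

Step 2
Reactants: 2 3,5-dimethoxy-4-(triisopropylsilyloxy)benzaldehyde
Product: 3 [3,5-dimethoxy-4-(triisopropylsilyloxy)phenyl]methanol
Conditions: NaBH4, MeOH/THF, 0 °C
Reagents that add atoms: none
Why: Borohydride reduction of the aryl aldehyde to the benzylic alcohol, to which the aryl silyl ether is inert.

Step 3
Reactants: 3 [3,5-dimethoxy-4-(triisopropylsilyloxy)phenyl]methanol
Product: 4 3,5-dimethoxy-4-(triisopropylsilyloxy)benzyl bromide
Conditions: PBr3, Et2O, 0 °C; used crude at once
Reagents that add atoms: phosphorus tribromide, BrP(Br)Br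
Why: PBr3 bromination, a substitution at the activated benzylic carbon that needs no strong acid or base; the electron-rich bromide is not chromatographed.

Step 4
Reactants: 5 (R)-4-benzyloxazolidin-2-one, 6 (E)-but-2-enoyl chloride (crotonyl chloride)
Product: 8 (R)-4-benzyl-3-[(E)-but-2-enoyl]oxazolidin-2-one, via N-lithio oxazolidinone 7 (not isolated)
Conditions: nBuLi, THF, −78 °C; then 6, −78 to 0 °C
Reagents that add atoms: none
Why: N-acylation of the lithiated oxazolidinone by the acid chloride, the standard preparation of N-enoyl imides, which leaves the (E)-alkene untouched.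

Step 5
Reactants: 8 (R)-4-benzyl-3-[(E)-but-2-enoyl]oxazolidin-2-one, 4 3,5-dimethoxy-4-(triisopropylsilyloxy)benzyl bromide
Product: 10 (R)-4-benzyl-3-[(R)-2-{[3,5-dimethoxy-4-(triisopropylsilyloxy)phenyl]methyl}but-3-enoyl]oxazolidin-2-one, via sodium (Z)-dienolate 9 (not isolated)
Conditions: NaN(SiMe3)2, THF, −78 °C; then 4, −78 to −45 °C; AcOH quench at −78 °C
Reagents that add atoms: none
Why: Gamma-deprotonation gives the chelated dienolate 9, which is alkylated at its alpha-carbon on the face remote from the auxiliary benzyl group (Evans-type asymmetric alkylation with deconjugation), so the (R)-auxiliary should deliver the (R)-configured centre that becomes C4, and the cold acidic quench prevents re-conjugation.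

Step 6
Reactants: 10 (R)-4-benzyl-3-[(R)-2-{[3,5-dimethoxy-4-(triisopropylsilyloxy)phenyl]methyl}but-3-enoyl]oxazolidin-2-one
Product: 11 (R)-2-{[3,5-dimethoxy-4-(triisopropylsilyloxy)phenyl]methyl}but-3-en-1-ol
Conditions: LiBH4, MeOH (2 equiv), Et2O, 0 °C
Reagents that add atoms: none
Why: Reductive cleavage of the exocyclic imide carbonyl by LiBH4 gives the primary alcohol and releases the auxiliary for re-use; once the carbonyl is gone the C4 centre is no longer acidic, and the alkene is not touched.

Step 7
Reactants: 12 vanillin (4-hydroxy-3-methoxybenzaldehyde)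
Product: 13 3-methoxy-4-(triisopropylsilyloxy)benzaldehyde
Conditions: TIPSCl, imidazole, DMF, rt
Reagents that add atoms: triisopropylsilyl chloride (TIPSCl), CC(C)[Si](Cl)(C(C)C)C(C)C
Why: Imidazole-mediated O-silylation of the phenol, giving the same robust protecting group as on the other arene so that both fall in one final operation.

Step 8
Reactants: 13 3-methoxy-4-(triisopropylsilyloxy)benzaldehyde
Product: 14 [3-methoxy-4-(triisopropylsilyloxy)phenyl]methanol
Conditions: NaBH4, MeOH/THF, 0 °C
Reagents that add atoms: none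
Why: Borohydride reduction of the aldehyde, chemoselective in the presence of the aryl silyl ether.

Step 9
Reactants: 14 [3-methoxy-4-(triisopropylsilyloxy)phenyl]methanol
Product: 15 3-methoxy-4-(triisopropylsilyloxy)benzyl 2,2,2-trichloroacetimidate
Conditions: Cl3CCN, DBU (10 mol %), CH2Cl2, 0 °C; filtered through Et3N-deactivated silica
Reagents that add atoms: trichloroacetonitrile, N#CC(Cl)(Cl)Cl
Why: Base-catalysed addition of the benzylic alcohol to the nitrile (trichloroacetimidate formation); the catalytic amidine base does not disturb the aryl silyl ether.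

Step 10
Reactants: 11 (R)-2-{[3,5-dimethoxy-4-(triisopropylsilyloxy)phenyl]methyl}but-3-en-1-ol, 15 3-methoxy-4-(triisopropylsilyloxy)benzyl 2,2,2-trichloroacetimidate
Product: 16 3-methoxy-4-(triisopropylsilyloxy)benzyl (R)-2-{[3,5-dimethoxy-4-(triisopropylsilyloxy)phenyl]methyl}but-3-en-1-yl ether
Conditions: PPTS (10 mol %), CH2Cl2/cyclohexane, 0 °C to rt; Et3N quench
Reagents that add atoms: none
Why: Mild acid activates the imidate as a benzylic electrophile stabilised by the para oxygen, which the primary alcohol captures (trichloroacetimidate benzylation), forming the O1–C2 bond without basic conditions that could move a silyl group; C4 is not involved.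

Step 11
Reactants: 16 3-methoxy-4-(triisopropylsilyloxy)benzyl (R)-2-{[3,5-dimethoxy-4-(triisopropylsilyloxy)phenyl]methyl}but-3-en-1-yl ether, 17 phenyl vinyl sulfone
Product: 18 3-methoxy-4-(triisopropylsilyloxy)benzyl (R,E)-2-{[3,5-dimethoxy-4-(triisopropylsilyloxy)phenyl]methyl}-4-(phenylsulfonyl)but-3-en-1-yl ether
Conditions: 17 (3 equiv), second-generation Hoveyda-Grubbs catalyst RuCl2(SIMes)(=CH-C6H4-2-OiPr) (5 mol %), CH2Cl2, 40 °C
Reagents that add atoms: none
Why: Olefin cross metathesis between the terminal alkene and the electron-poor phenyl vinyl sulfone, which does not homodimerise, should give the (E)-vinyl sulfone with loss of ethene under neutral conditions that cannot epimerise the allylic C4 centre.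

Step 12
Reactants: 18 3-methoxy-4-(triisopropylsilyloxy)benzyl (R,E)-2-{[3,5-dimethoxy-4-(triisopropylsilyloxy)phenyl]methyl}-4-(phenylsulfonyl)but-3-en-1-yl ether
Product: 23 (2R,3R,4R)-2-[3-methoxy-4-(triisopropylsilyloxy)phenyl]-4-{[3,5-dimethoxy-4-(triisopropylsilyloxy)phenyl]methyl}-3-[(phenylsulfonyl)methyl]tetrahydrofuran, via benzylic alpha-alkoxy radical 19 (not isolated), via cyclised alpha-sulfonyl radical 20 (not isolated), via C2-epimeric sulfone 21 (not isolated), via ring C2 radical 22 (not isolated)
Conditions: (nBu4N)4[W10O32] (2 mol %), MeCN/PhCF3 (0.02 M, degassed), 390 nm LEDs, rt, Ar; then iPr3SiSH (10 mol %), irradiation continued, rt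
Reagents that add atoms: none
Why: Proposed new method: photoexcited [W10O32]4−, an electrophilic hydrogen-atom abstractor, takes a hydrogen from the vanillyl OCH2 group of 18 to give the captodatively stabilised radical 19, whose C2 adds to the beta-carbon (C3) of the vinyl sulfone, and the electrophilic radical 20 recovers a hydrogen atom from the reduced cluster, so the ring closure is a redox-neutral isomerisation. The closest known reaction types are the decatungstate-photocatalysed Giese hydroalkylation of vinyl sulfones by ether and benzylic C–H donors, which is intermolecular, and the 5-exo cyclisation of 2-oxa-5-hexenyl (alpha-alkoxy) radicals made from selenoacetals; joining the two on a benzylic ether is the new element. The tetrahydrofuran, the only ring formed, closes 5-exo-trig because the nucleophilic radical is polarity-matched with the sulfone beta-carbon, whereas 6-endo attack would have to occur at the alpha-carbon and an unactivated vinyl group would trap so stabilised a radical too slowly. C3 is controlled by C4, whose arylmethyl group sits pseudo-equatorial in the chair-like transition state so that the new CH2SO2Ph arm ends trans to it. C2 is not left to kinetic control, because the same chair with the aryl group outside leads to the 2,3-cis epimer 21: the tertiary C2–H of the product, benzylic and alpha to oxygen, is the weakest C–H bond left and is exchanged reversibly through radical 22 by the thiyl/thiol pair of iPr3SiSH (thiol-mediated epimerisation of alpha-oxy C–H centres is known), which should drain the mixture into the thermodynamically preferred all-trans sulfone 23. The step needs abstraction at the OCH2 group only, secured by its double activation (radicals at the other benzylic CH2 or at C5 could close only three-membered rings and are repaired by hydrogen return, and the allylic C4–H is deactivated by the electron-poor alkene), and high dilution keeps intermolecular addition down.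

Step 13
Reactants: 23 (2R,3R,4R)-2-[3-methoxy-4-(triisopropylsilyloxy)phenyl]-4-{[3,5-dimethoxy-4-(triisopropylsilyloxy)phenyl]methyl}-3-[(phenylsulfonyl)methyl]tetrahydrofuran
Product: 24 (2R,3R,4R)-2-[3-methoxy-4-(triisopropylsilyloxy)phenyl]-4-{[3,5-dimethoxy-4-(triisopropylsilyloxy)phenyl]methyl}-3-methyltetrahydrofuran
Conditions: 5% Na(Hg), Na2HPO4, MeOH/THF, −20 to 0 °C
Reagents that add atoms: none
Why: Reductive desulfonylation, a two-electron cleavage of the alkyl C–S bond followed by protonation, leaves the C3 methyl group; the phosphate buffer keeps the medium from turning basic, and none of the three stereocentres takes part.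

Step 14
Reactants: 24 (2R,3R,4R)-2-[3-methoxy-4-(triisopropylsilyloxy)phenyl]-4-{[3,5-dimethoxy-4-(triisopropylsilyloxy)phenyl]methyl}-3-methyltetrahydrofuran
Product: 25 (2R,3R,4R)-2-(4-hydroxy-3-methoxyphenyl)-4-[(4-hydroxy-3,5-dimethoxyphenyl)methyl]-3-methyltetrahydrofuran (CID53359708)
Conditions: nBu4NF, AcOH (1 equiv per fluoride), THF, 0 °C
Reagents that add atoms: none
Why: Fluoride-induced cleavage of both aryl Si–O bonds (desilylation) releases the two phenols; acetic acid buffers the phenoxides against air oxidation and quinone-methide opening at C2, and stronger acid is avoided because it would ionise the C2 benzylic ether toward attack by the syringyl ring.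

Compound list
1 | syringaldehyde | COc1cc(C=O)cc(OC)c1O | starting material
2 | 3,5-dimethoxy-4-(triisopropylsilyloxy)benzaldehyde | COc1cc(C=O)cc(OC)c1O[Si](C(C)C)(C(C)C)C(C)C | intermediate
3 | [3,5-dimethoxy-4-(triisopropylsilyloxy)phenyl]methanol | COc1cc(CO)cc(OC)c1O[Si](C(C)C)(C(C)C)C(C)C | intermediate
4 | 3,5-dimethoxy-4-(triisopropylsilyloxy)benzyl bromide | COc1cc(CBr)cc(OC)c1O[Si](C(C)C)(C(C)C)C(C)C | intermediate
5 | (R)-4-benzyloxazolidin-2-one | O=C1N[C@H](Cc2ccccc2)CO1 | starting material
6 | (E)-but-2-enoyl chloride | C/C=C/C(=O)Cl | starting material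
7 | N-lithio derivative of 5 (not isolated) | [Li+].O=C1[N-][C@H](Cc2ccccc2)CO1 | intermediate
8 | (R)-4-benzyl-3-[(E)-but-2-enoyl]oxazolidin-2-one | C/C=C/C(=O)N1[C@H](Cc2ccccc2)COC1=O | intermediate
9 | sodium (Z)-dienolate of 8 (not isolated) | [Na+].[O-]/C(=C\C=C)N1[C@H](Cc2ccccc2)COC1=O | intermediate
10 | (R)-4-benzyl-3-[(R)-2-{[3,5-dimethoxy-4-(triisopropylsilyloxy)phenyl]methyl}but-3-enoyl]oxazolidin-2-one | O=C(N1[C@H](Cc2ccccc2)COC1=O)[C@H](Cc3cc(OC)c(O[Si](C(C)C)(C(C)C)C(C)C)c(OC)c3)C=C | intermediate
11 | (R)-2-{[3,5-dimethoxy-4-(triisopropylsilyloxy)phenyl]methyl}but-3-en-1-ol | OC[C@H](Cc1cc(OC)c(O[Si](C(C)C)(C(C)C)C(C)C)c(OC)c1)C=C | intermediate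
12 | vanillin | COc1cc(C=O)ccc1O | starting material
13 | 3-methoxy-4-(triisopropylsilyloxy)benzaldehyde | COc1cc(C=O)ccc1O[Si](C(C)C)(C(C)C)C(C)C | intermediate
14 | [3-methoxy-4-(triisopropylsilyloxy)phenyl]methanol | COc1cc(CO)ccc1O[Si](C(C)C)(C(C)C)C(C)C | intermediate
15 | 3-methoxy-4-(triisopropylsilyloxy)benzyl 2,2,2-trichloroacetimidate | COc1cc(COC(=N)C(Cl)(Cl)Cl)ccc1O[Si](C(C)C)(C(C)C)C(C)C | intermediate
16 | 3-methoxy-4-(triisopropylsilyloxy)benzyl (R)-2-{[3,5-dimethoxy-4-(triisopropylsilyloxy)phenyl]methyl}but-3-en-1-yl ether | COc1cc(COC[C@H](Cc2cc(OC)c(O[Si](C(C)C)(C(C)C)C(C)C)c(OC)c2)C=C)ccc1O[Si](C(C)C)(C(C)C)C(C)C | intermediate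
17 | phenyl vinyl sulfone | C=CS(=O)(=O)c1ccccc1 | starting material
18 | 3-methoxy-4-(triisopropylsilyloxy)benzyl (R,E)-2-{[3,5-dimethoxy-4-(triisopropylsilyloxy)phenyl]methyl}-4-(phenylsulfonyl)but-3-en-1-yl ether | COc1cc(COC[C@H](Cc2cc(OC)c(O[Si](C(C)C)(C(C)C)C(C)C)c(OC)c2)/C=C/S(=O)(=O)c3ccccc3)ccc1O[Si](C(C)C)(C(C)C)C(C)C | intermediate
19 | radical from 18 by loss of one hydrogen of the vanillyl OCH2 group (not isolated) | COc1cc([CH]OC[C@H](Cc2cc(OC)c(O[Si](C(C)C)(C(C)C)C(C)C)c(OC)c2)/C=C/S(=O)(=O)c3ccccc3)ccc1O[Si](C(C)C)(C(C)C)C(C)C | intermediate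
20 | cyclised 3,4-trans tetrahydrofuran-3-yl(phenylsulfonyl)methyl radical, both C2 epimers (not isolated) | COc1cc(C2OC[C@H](Cc3cc(OC)c(O[Si](C(C)C)(C(C)C)C(C)C)c(OC)c3)[C@H]2[CH]S(=O)(=O)c4ccccc4)ccc1O[Si](C(C)C)(C(C)C)C(C)C | intermediate
21 | (2S,3R,4R) epimer of 23, 2,3-cis-3,4-trans (not isolated) | COc1cc([C@H]2OC[C@H](Cc3cc(OC)c(O[Si](C(C)C)(C(C)C)C(C)C)c(OC)c3)[C@H]2CS(=O)(=O)c4ccccc4)ccc1O[Si](C(C)C)(C(C)C)C(C)C | intermediate
22 | planar C2 radical of the cyclised sulfone, 3,4-trans (not isolated) | COc1cc([C]2OC[C@H](Cc3cc(OC)c(O[Si](C(C)C)(C(C)C)C(C)C)c(OC)c3)[C@H]2CS(=O)(=O)c4ccccc4)ccc1O[Si](C(C)C)(C(C)C)C(C)C | intermediate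
23 | (2R,3R,4R)-2-[3-methoxy-4-(triisopropylsilyloxy)phenyl]-4-{[3,5-dimethoxy-4-(triisopropylsilyloxy)phenyl]methyl}-3-[(phenylsulfonyl)methyl]tetrahydrofuran | COc1cc([C@@H]2OC[C@H](Cc3cc(OC)c(O[Si](C(C)C)(C(C)C)C(C)C)c(OC)c3)[C@H]2CS(=O)(=O)c4ccccc4)ccc1O[Si](C(C)C)(C(C)C)C(C)C | intermediate
24 | (2R,3R,4R)-2-[3-methoxy-4-(triisopropylsilyloxy)phenyl]-4-{[3,5-dimethoxy-4-(triisopropylsilyloxy)phenyl]methyl}-3-methyltetrahydrofuran | COc1cc([C@@H]2OC[C@H](Cc3cc(OC)c(O[Si](C(C)C)(C(C)C)C(C)C)c(OC)c3)[C@H]2C)ccc1O[Si](C(C)C)(C(C)C)C(C)C | intermediate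
25 | (2R,3R,4R)-2-(4-hydroxy-3-methoxyphenyl)-4-[(4-hydroxy-3,5-dimethoxyphenyl)methyl]-3-methyltetrahydrofuran | COc1cc([C@@H]2OC[C@H](Cc3cc(OC)c(O)c(OC)c3)[C@H]2C)ccc1O | target

Total step count: 14 steps.
Longest linear sequence: 10 steps (1, 2, 3, 5, 6, 10, 11, 12, 13, 14, from syringaldehyde).

Steps most likely to fail

Step 12 (proposed new method). Hydrogen-atom abstraction may be slow or unselective on so electron-rich a substrate (electron transfer from the arenes to the excited cluster, attack at other C–H bonds), closure may lose to intermolecular addition, or the equilibration at C2 may stall short of the all-trans isomer. The fallback is a conventional nBu3SnH chain; it sets out from alcohol 11 and returns at sulfone 23. Cross metathesis of 11 with 17 under the conditions of step 11 should give the hydroxy vinyl sulfone (R,E)-2-{[3,5-dimethoxy-4-(triisopropylsilyloxy)phenyl]methyl}-4-(phenylsulfonyl)but-3-en-1-ol F1. Me3SiCl/Et3N turns it into its trimethylsilyl ether F2. Condensation of F2 with aldehyde 13 and PhSSiMe3 under catalytic Me3SiOTf (CH2Cl2, −78 °C) gives the mixed O,S-acetal F3; both epimers at the acetal carbon serve. Slow addition of nBu3SnH with AIBN in benzene at 80 °C removes the phenylthio group and generates radical 19 without any C–H abstraction. The 5-exo closure to 20 and hydrogen transfer from the stannane then give the cyclised sulfone as a mixture of 21 and 23, which iPr3SiSH (10 mol %) and AIBN at 80 °C equilibrate toward 23.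

Step 10. Under acid the benzylic electrophile may alkylate the very electron-rich syringyl ring (Friedel–Crafts benzylation) in place of the hydroxyl group, the product ether may ionise again, and the imidate may rearrange to the N-benzyl amide. The fallback runs under basic SN2 conditions, from alcohols 14 and 11 back to ether 16. PBr3 (Et2O, 0 °C) converts 14 into 3-methoxy-4-(triisopropylsilyloxy)benzyl bromide F4. NaH (THF/DMF, 0 °C) converts 11 into its sodium alkoxide F5. Williamson alkylation of F5 with F4 (cat. nBu4NI) gives 16; the bulky silyl groups are relied on to resist transfer to the alkoxide.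

Step 11. Metathesis may be slow at an alkene flanked by the branched carbon C4, so that catalyst decay and homodimerisation of 16 take over. The fallback is iodosulfonylation and elimination, from 16 back to 18. PhSO2Na and I2 (EtOAc/H2O, rt, daylight) generate benzenesulfonyl iodide, whose radical-chain addition to the terminal alkene should give the beta-iodo sulfone F6, with the sulfonyl group on the terminal carbon and both epimers at the CHI carbon. Et3N (CH2Cl2, 0 °C) then eliminates hydrogen iodide to the (E)-vinyl sulfone 18; so mild a base is chosen so that the product does not drift to the allyl sulfone.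

Further compounds
F1 | step 12 | (R,E)-2-{[3,5-dimethoxy-4-(triisopropylsilyloxy)phenyl]methyl}-4-(phenylsulfonyl)but-3-en-1-ol | OC[C@H](Cc1cc(OC)c(O[Si](C(C)C)(C(C)C)C(C)C)c(OC)c1)/C=C/S(=O)(=O)c2ccccc2
F2 | step 12 | trimethylsilyl ether of F1 | C[Si](C)(C)OC[C@H](Cc1cc(OC)c(O[Si](C(C)C)(C(C)C)C(C)C)c(OC)c1)/C=C/S(=O)(=O)c2ccccc2
F3 | step 12 | mixed O,S-acetal of aldehyde 13 with F1 and thiophenol, both epimers at the acetal carbon | COc1cc(C(Sc2ccccc2)OC[C@H](Cc3cc(OC)c(O[Si](C(C)C)(C(C)C)C(C)C)c(OC)c3)/C=C/S(=O)(=O)c4ccccc4)ccc1O[Si](C(C)C)(C(C)C)C(C)C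
F4 | step 10 | 3-methoxy-4-(triisopropylsilyloxy)benzyl bromide | COc1cc(CBr)ccc1O[Si](C(C)C)(C(C)C)C(C)C
F5 | step 10 | sodium alkoxide of 11 | [Na+].[O-]C[C@H](Cc1cc(OC)c(O[Si](C(C)C)(C(C)C)C(C)C)c(OC)c1)C=C
F6 | step 11 | beta-iodo sulfone from 16, 3-iodo-4-(phenylsulfonyl)butyl ether, both epimers at the CHI carbon | COc1cc(COC[C@H](Cc2cc(OC)c(O[Si](C(C)C)(C(C)C)C(C)C)c(OC)c2)C(I)CS(=O)(=O)c3ccccc3)ccc1O[Si](C(C)C)(C(C)C)C(C)C
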